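## Plan

1. Numbering follows isochromene (O2, C1, C3, C4, C4a, C5–C8, C8a). The carbocycle C4a–C5–C6–C7–C8–C8a is a polyketide-type oxo array: C6 and C8 are carbonyls on both sides of quaternary C7, C5 is an enolised carbonyl next to C6, and C4a and C8a are the α-carbons of C5 and C8. C5–C6 is therefore an acylation (Claisen) bond and C4a–C8a an aldol bond.
2. Retrosynthesis: remove the C5 silyl group, open the pyran at O2–C1/C1=C8a (C1 is added last as a formyl equivalent), then cut C5–C6 and C4a–C8a together. This divides the carbocycle into a four-carbon 2-hydroxy-2-methyl-3-oxobutanoate unit (C6–C7–C8–C8a; C8a nucleophile, C6 acyl) and a two-carbon α-silyloxy ketone unit (C5 nucleophile, C4a carbonyl) that carries C4, C3 and the side chain.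
3. Helpers: fragment A is a 1,3-dioxolan-4-one whose pivalaldehyde acetal falls off in the key step, with C8 masked as a silyl enol ether. Fragment B is a vinylogous ester whose 2-alkylidene-tetrahydrofuran ring masks the C3 ketone and the side-chain hydroxyl and opens in the last step. The C5 oxygen stays silylated to the end.
4. Forward order: the two fragments (four steps each), the carbocycle in one flask (key step), the C7 butanoate, C1 by aminomethylenation, then the pyran ring by an acid-mediated ring switch and desilylation.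
5. Stereochemistry: C7 (R) is the only stereocentre. It comes from (S)-lactic acid by self-regeneration of the stereocentre (aldol of the cis-2-tert-butyl-dioxolanone enolate anti to tert-butyl). The lactate carboxyl becomes C6 and the lactate oxygen the ester oxygen; no later step makes or breaks a bond at C7.

Key step: step 9

Remark: the exocyclic enol ether in 12–16, F2–F4 and the aminomethylidene group of 16 may form as E/Z mixtures; these geometries disappear in step 12 and are left unspecified in the SMILES. Compounds 14 and 15 are drawn as the tautomer with the C4a=C5 double bond; the C4a=C8a isomer would react in the same way.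

## Route

Step 1
Reactants: 1 (S)-lactic acid; 2 pivalaldehyde
Product: 3 (2S,5S)-2-tert-butyl-5-methyl-1,3-dioxolan-4-one (cis)
Conditions: TsOH·H2O (cat.), pentane, reflux, water separator; crystallisation of the cis isomer
Reagents that add atoms: none
Why: Acid-catalysed acetalisation of an α-hydroxy acid with azeotropic removal of water; the cis acetal should predominate and is purified by crystallisation, so the lactate configuration is stored in the acetal carbon.

Step 2
Reactants: 3 (2S,5S)-2-tert-butyl-5-methyl-1,3-dioxolan-4-one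
Product: 4 (2S,5R)-2-tert-butyl-5-(1-hydroxyethyl)-5-methyl-1,3-dioxolan-4-one (carbinol epimers)
Conditions: LiN(i-Pr)2, THF, −78 °C; MeCHO, −78 °C; aq. NH4Cl
Reagents that add atoms: acetaldehyde, CC=O
Why: Aldol addition of a dioxolanone lithium enolate; the aldehyde should enter trigonal C5 anti to the tert-butyl group, which sets the quaternary centre (5R, the later C7) under control of the acetal carbon, while the carbinol configuration is irrelevant.

Step 3
Reactants: 4 (2S,5R)-2-tert-butyl-5-(1-hydroxyethyl)-5-methyl-1,3-dioxolan-4-one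
Product: 5 (2S,5R)-5-acetyl-2-tert-butyl-5-methyl-1,3-dioxolan-4-one
Conditions: Dess–Martin periodinane, NaHCO3, CH2Cl2, rt
Reagents that add atoms: none
Why: Dess–Martin oxidation of a secondary alcohol to the methyl ketone under buffered conditions; the quaternary centre has no α-hydrogen and cannot epimerise.

Step 4
Reactants: 5 (2S,5R)-5-acetyl-2-tert-butyl-5-methyl-1,3-dioxolan-4-one
Product: 6 (2S,5R)-2-tert-butyl-5-{1-[(tert-butyldimethylsilyl)oxy]ethenyl}-5-methyl-1,3-dioxolan-4-one
Conditions: t-BuMe2SiOTf, Et3N, CH2Cl2, 0 °C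
Reagents that add atoms: tert-butyldimethylsilyl trifluoromethanesulfonate, CC(C)(C)[Si](C)(C)OS(=O)(=O)C(F)(F)F
Why: Soft enolisation and O-silylation of a methyl ketone; only the methyl group can enolise, so one silyl enol ether should form, which removes the acidic hydrogens and stores the C8a nucleophile.

Step 5
Reactants: 7 5-chloropentan-2-one; 8 ethyl [(tert-butyldimethylsilyl)oxy]acetate
Product: 9 1-[(tert-butyldimethylsilyl)oxy]-7-chloroheptane-2,4-dione
Conditions: LiN(i-Pr)2 (2 equiv), 7 (2 equiv), THF, −78 °C; then 8, −78 → −30 °C; aq. NH4Cl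
Reagents that add atoms: none
Why: Crossed Claisen condensation of the kinetic methyl-side lithium enolate of a methyl ketone with an α-silyloxy ester to a 1,3-diketone; the second equivalent of enolate takes up the acidic product and the low temperature should keep the alkyl chloride intact.

Step 6
Reactants: 9 1-[(tert-butyldimethylsilyl)oxy]-7-chloroheptane-2,4-dione
Product: 10 1-[(tert-butyldimethylsilyl)oxy]-7-chloro-3-diazoheptane-2,4-dione
Conditions: 4-acetamidobenzenesulfonyl azide, Et3N, MeCN, 0 °C → rt
Reagents that add atoms: 4-acetamidobenzenesulfonyl azide, CC(=O)Nc1ccc(cc1)S(=O)(=O)N=[N+]=[N-]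
Why: Regitz diazo transfer to the activated methylene of a 1,3-diketone.

Step 7
Reactants: 10 1-[(tert-butyldimethylsilyl)oxy]-7-chloro-3-diazoheptane-2,4-dione
Product: 11 1-[(tert-butyldimethylsilyl)oxy]-7-chloro-3-methoxyheptane-2,4-dione
Conditions: Rh2(OAc)4 (1 mol %), MeOH (5 equiv), CH2Cl2, 25–40 °C
Reagents that add atoms: methanol, CO
Why: Rhodium-carbenoid O–H insertion of a 2-diazo-1,3-dicarbonyl compound into methanol, which places the methoxy group on the future C4.

Step 8
Reactants: 11 1-[(tert-butyldimethylsilyl)oxy]-7-chloro-3-methoxyheptane-2,4-dione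
Product: 12 1-[(tert-butyldimethylsilyl)oxy]-3-(dihydrofuran-2(3H)-ylidene)-3-methoxypropan-2-one
Conditions: K2CO3, DMF, rt → 40 °C
Reagents that add atoms: none
Why: Intramolecular O-alkylation of the diketone enolate (5-exo-tet; C-alkylation would need the disfavoured 5-(enolendo)-exo-tet mode) should give the 2-alkylidene-tetrahydrofuran, a vinylogous ester that fixes the C3 enol oxygen, masks the side-chain hydroxyl and leaves C5 as the only site for kinetic α′-deprotonation.

Step 9
Reactants: 12 1-[(tert-butyldimethylsilyl)oxy]-3-(dihydrofuran-2(3H)-ylidene)-3-methoxypropan-2-one; 6 (2S,5R)-2-tert-butyl-5-{1-[(tert-butyldimethylsilyl)oxy]ethenyl}-5-methyl-1,3-dioxolan-4-one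
Product: 14 (2R)-4-[(tert-butyldimethylsilyl)oxy]-5-[(dihydrofuran-2(3H)-ylidene)(methoxy)methyl]-2-hydroxy-2-methylcyclohex-4-ene-1,3-dione, via acyclic Claisen adduct 13 (not isolated)
Conditions: 12, LiN(i-Pr)2 (1.05 equiv), THF, −78 °C; 6, −78 → −30 °C; volatiles (THF, pivalaldehyde, i-Pr2NH) removed in vacuo; CH2Cl2, Me3SiOTf (3 equiv), −78 → 0 °C; aq. NaHCO3, then dilute citric acid
Reagents that add atoms: none
Why: Proposed new method: the kinetic α′-lithium enolate of vinylogous ester 12 (C5) should acylate at the ring carbonyl of 6 (C6) in a crossed Claisen condensation, the dioxolanone collapsing with loss of pivalaldehyde so that the chiral acetal acts as a traceless acyl donor; Me3SiOTf then silylates the freed C7 hydroxyl and the 1,3-diketone and triggers an intramolecular Mukaiyama aldol addition of the C8 silyl enol ether (C8a) to C4a, and loss of silanol toward C5 gives the 2-silyloxy-enone 14. The closest known reaction types are the Claisen acylation of ketone enolates by lactones and other activated esters (1,3-dioxolan-4-ones are opened at this carbonyl by amines, alkoxides and their own enolates), the Staunton–Weinreb and Hauser [4+2] annulations of a 1,4-donor–acceptor, and the Lewis-acid-mediated intramolecular Mukaiyama aldol condensation. The one ring that closes, the carbocycle, closes in a 6-(enolendo)-exo-trig aldol mode at C4a, while the dioxolanone ring opens. No new stereocentre survives (C5 and C4a end trigonal), and C7 keeps the configuration of 6 because no bond to it is made or broken. The step needs C5 (α′) over γ-deprotonation of 12, which kinetic amide-base conditions on a vinylogous ester should secure, and acylation at the lactone only, which is secured because 6 has neither an acidic hydrogen nor a free ketone. It also needs C–C instead of C–O closure at C4a (3(2H)-furanone formation by the C7 oxygen), which in situ O-silylation and the higher nucleophilicity of the enol ether carbon should secure, and attack at C4a and not at C3, which ring size (six against eight) enforces.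

Step 10
Reactants: 14 (2R)-4-[(tert-butyldimethylsilyl)oxy]-5-[(dihydrofuran-2(3H)-ylidene)(methoxy)methyl]-2-hydroxy-2-methylcyclohex-4-ene-1,3-dione
Product: 15 (1R)-3-[(tert-butyldimethylsilyl)oxy]-4-[(dihydrofuran-2(3H)-ylidene)(methoxy)methyl]-1-methyl-2,6-dioxocyclohex-3-en-1-yl butanoate
Conditions: (n-PrCO)2O, DMAP (cat.), Et3N, CH2Cl2, 0 °C → rt
Reagents that add atoms: butanoic anhydride, CCCC(=O)OC(=O)CCC
Why: DMAP-catalysed acyl transfer to the tertiary α-ketol, the only free hydroxyl at this stage; acylation now also blocks later furanone formation by the C7 oxygen.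

Step 11
Reactants: 15 (1R)-3-[(tert-butyldimethylsilyl)oxy]-4-[(dihydrofuran-2(3H)-ylidene)(methoxy)methyl]-1-methyl-2,6-dioxocyclohex-3-en-1-yl butanoate
Product: 16 (1R)-3-[(tert-butyldimethylsilyl)oxy]-4-[(dihydrofuran-2(3H)-ylidene)(methoxy)methyl]-5-[(dimethylamino)methylidene]-1-methyl-2,6-dioxocyclohex-3-en-1-yl butanoate
Conditions: Me2NCH(OMe)2 (3 equiv), toluene, 50 °C
Reagents that add atoms: N,N-dimethylformamide dimethyl acetal, COC(OC)N(C)C
Why: Condensation of the activated C8a methylene (α to the C8 ketone and vinylogous to C6) with an amide acetal should give the enaminone, which introduces C1 at the aldehyde oxidation level under non-basic conditions.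

Step 12
Reactants: 16 (1R)-3-[(tert-butyldimethylsilyl)oxy]-4-[(dihydrofuran-2(3H)-ylidene)(methoxy)methyl]-5-[(dimethylamino)methylidene]-1-methyl-2,6-dioxocyclohex-3-en-1-yl butanoate
Product: 18 (7R)-5-hydroxy-3-(3-hydroxypropyl)-4-methoxy-7-methyl-6,8-dioxo-7,8-dihydro-6H-isochromen-7-yl butanoate (target), via 5-O-silyl isochromenedione 17 (not isolated)
Conditions: TFA, THF/H2O (4:1), 0 °C → rt; then Et3N·3HF, rt
Reagents that add atoms: water, O
Why: Aqueous acid should hydrolyse the vinylogous enol ether to the C3 ketone and free the side-chain alcohol, the C3 enol oxygen then closes the pyran on C1 by 6-endo-trig addition–elimination with loss of dimethylamine, and fluoride finally cleaves the silyl enol ether to the C5 enol; C7 is not involved.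

## Compound list

1 | (S)-lactic acid | C[C@H](O)C(=O)O | starting material
2 | pivalaldehyde | CC(C)(C)C=O | starting material
3 | (2S,5S)-2-tert-butyl-5-methyl-1,3-dioxolan-4-one | C[C@@H]1O[C@H](C(C)(C)C)OC1=O | intermediate
4 | (2S,5R)-2-tert-butyl-5-(1-hydroxyethyl)-5-methyl-1,3-dioxolan-4-one (carbinol epimers) | CC(O)[C@@]1(C)O[C@H](C(C)(C)C)OC1=O | intermediate
5 | (2S,5R)-5-acetyl-2-tert-butyl-5-methyl-1,3-dioxolan-4-one | CC(=O)[C@@]1(C)O[C@H](C(C)(C)C)OC1=O | intermediate
6 | (2S,5R)-2-tert-butyl-5-{1-[(tert-butyldimethylsilyl)oxy]ethenyl}-5-methyl-1,3-dioxolan-4-one | C=C(O[Si](C)(C)C(C)(C)C)[C@@]1(C)O[C@H](C(C)(C)C)OC1=O | intermediate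
7 | 5-chloropentan-2-one | CC(=O)CCCCl | starting material
8 | ethyl [(tert-butyldimethylsilyl)oxy]acetate | CCOC(=O)CO[Si](C)(C)C(C)(C)C | starting material
9 | 1-[(tert-butyldimethylsilyl)oxy]-7-chloroheptane-2,4-dione | CC(C)(C)[Si](C)(C)OCC(=O)CC(=O)CCCCl | intermediate
10 | 1-[(tert-butyldimethylsilyl)oxy]-7-chloro-3-diazoheptane-2,4-dione | CC(C)(C)[Si](C)(C)OCC(=O)C(=[N+]=[N-])C(=O)CCCCl | intermediate
11 | 1-[(tert-butyldimethylsilyl)oxy]-7-chloro-3-methoxyheptane-2,4-dione | CC(C)(C)[Si](C)(C)OCC(=O)C(OC)C(=O)CCCCl | intermediate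
12 | 1-[(tert-butyldimethylsilyl)oxy]-3-(dihydrofuran-2(3H)-ylidene)-3-methoxypropan-2-one | CC(C)(C)[Si](C)(C)OCC(=O)C(OC)=C1CCCO1 | intermediate
13 | (3R)-2,5-bis[(tert-butyldimethylsilyl)oxy]-7-(dihydrofuran-2(3H)-ylidene)-3-hydroxy-7-methoxy-3-methylhept-1-ene-4,6-dione | C=C(O[Si](C)(C)C(C)(C)C)[C@@](C)(O)C(=O)C(O[Si](C)(C)C(C)(C)C)C(=O)C(OC)=C1CCCO1 | intermediate (not isolated)
14 | (2R)-4-[(tert-butyldimethylsilyl)oxy]-5-[(dihydrofuran-2(3H)-ylidene)(methoxy)methyl]-2-hydroxy-2-methylcyclohex-4-ene-1,3-dione | C[C@@]1(O)C(=O)CC(C(OC)=C2CCCO2)=C(O[Si](C)(C)C(C)(C)C)C1=O | intermediate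
15 | (1R)-3-[(tert-butyldimethylsilyl)oxy]-4-[(dihydrofuran-2(3H)-ylidene)(methoxy)methyl]-1-methyl-2,6-dioxocyclohex-3-en-1-yl butanoate | CCCC(=O)O[C@]1(C)C(=O)CC(C(OC)=C2CCCO2)=C(O[Si](C)(C)C(C)(C)C)C1=O | intermediate
16 | (1R)-3-[(tert-butyldimethylsilyl)oxy]-4-[(dihydrofuran-2(3H)-ylidene)(methoxy)methyl]-5-[(dimethylamino)methylidene]-1-methyl-2,6-dioxocyclohex-3-en-1-yl butanoate | CCCC(=O)O[C@]1(C)C(=O)C(=CN(C)C)C(C(OC)=C2CCCO2)=C(O[Si](C)(C)C(C)(C)C)C1=O | intermediate
17 | (7R)-5-[(tert-butyldimethylsilyl)oxy]-3-(3-hydroxypropyl)-4-methoxy-7-methyl-6,8-dioxo-7,8-dihydro-6H-isochromen-7-yl butanoate | CCCC(=O)O[C@]1(C)C(=O)C2=COC(CCCO)=C(OC)C2=C(O[Si](C)(C)C(C)(C)C)C1=O | intermediate (not isolated)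
18 | (7R)-5-hydroxy-3-(3-hydroxypropyl)-4-methoxy-7-methyl-6,8-dioxo-7,8-dihydro-6H-isochromen-7-yl butanoate | CCCC(=O)O[C@]1(C)C(=O)C2=COC(CCCO)=C(OC)C2=C(O)C1=O | target

## Step count and risks

Total steps: 12. Longest linear sequence: 8 steps (steps 1–4 or 5–8, then 9–12).

Steps most likely to fail:

Step 9 (proposed new method). Acyl transfer to the hindered C6 carbonyl may be slower than enolate equilibration or self-condensation of 12. After acylation, the C7 oxygen may close onto C4a (furanone formation), or the enol silyl group may be lost before the C–C closure. The fallback uses known reactions, puts the butanoate on C7 before the annulation and runs the two bond formations separately. It sets out from 6, which is opened at the acyl carbon with PhSLi (from PhSH and n-BuLi, THF, −78 → 0 °C, pivalaldehyde lost), and the tertiary lithium alkoxide is trapped with butanoyl chloride to give S-phenyl (2R)-2-(butanoyloxy)-3-[(tert-butyldimethylsilyl)oxy]-2-methylbut-3-enethioate F1. Claisen acylation of the lithium enolate of 12 with this thioester should give (3R)-2,5-bis[(tert-butyldimethylsilyl)oxy]-7-(dihydrofuran-2(3H)-ylidene)-7-methoxy-3-methyl-4,6-dioxohept-1-en-3-yl butanoate F2. A separate TiCl4-mediated intramolecular Mukaiyama aldol condensation (CH2Cl2, −78 °C) should then close the carbocycle. The fallback comes back to the route at compound 15, so step 10 is not needed.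

Step 12. The C5 silyl group may be lost before the pyran has closed, followed by five-membered ring closure between the C5 oxygen and the freed C3 ketone (Paal–Knorr-type furan formation), or C1 may be lost by hydrolysis. The fallback sets out from 16 and never frees the C3 ketone. Only the enaminone is hydrolysed (wet silica gel or two-phase aqueous oxalic acid) to (1R)-3-[(tert-butyldimethylsilyl)oxy]-4-[(dihydrofuran-2(3H)-ylidene)(methoxy)methyl]-5-(hydroxymethylidene)-1-methyl-2,6-dioxocyclohex-3-en-1-yl butanoate F3. Anhydrous acid (pyridinium p-toluenesulfonate, CH2Cl2, molecular sieves) should then effect an intramolecular vinylic transetherification, in which the C1 enol oxygen adds to C3 of the alkylidene-tetrahydrofuran and the ring oxygen leaves as the side-chain hydroxyl. This isomerisation comes back to the route at compound 17, which is desilylated with Et3N·3HF as before.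

Step 11. Methanol set free at the temperature needed may attack the acyloxy-1,3-dione (retro-Claisen ring cleavage or ester loss), or condensation may occur at the tetrahydrofuran α-methylene. The fallback sets out from 15 and introduces C1 on the acid side: HC(OMe)3, Ac2O, ZnCl2 (cat.), 80 °C should give (1R)-3-[(tert-butyldimethylsilyl)oxy]-4-[(dihydrofuran-2(3H)-ylidene)(methoxy)methyl]-5-(methoxymethylidene)-1-methyl-2,6-dioxocyclohex-3-en-1-yl butanoate F4. Under the first-stage conditions of step 12 (TFA, THF/H2O) this closes the pyran with loss of methanol instead of dimethylamine and comes back to the route at compound 17.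

Further compounds
F1 | step 9 | S-phenyl (2R)-2-(butanoyloxy)-3-[(tert-butyldimethylsilyl)oxy]-2-methylbut-3-enethioate | C=C(O[Si](C)(C)C(C)(C)C)[C@@](C)(OC(=O)CCC)C(=O)Sc1ccccc1
F2 | step 9 | (3R)-2,5-bis[(tert-butyldimethylsilyl)oxy]-7-(dihydrofuran-2(3H)-ylidene)-7-methoxy-3-methyl-4,6-dioxohept-1-en-3-yl butanoate | C=C(O[Si](C)(C)C(C)(C)C)[C@@](C)(OC(=O)CCC)C(=O)C(O[Si](C)(C)C(C)(C)C)C(=O)C(OC)=C1CCCO1
F3 | step 12 | (1R)-3-[(tert-butyldimethylsilyl)oxy]-4-[(dihydrofuran-2(3H)-ylidene)(methoxy)methyl]-5-(hydroxymethylidene)-1-methyl-2,6-dioxocyclohex-3-en-1-yl butanoate | CCCC(=O)O[C@]1(C)C(=O)C(=CO)C(C(OC)=C2CCCO2)=C(O[Si](C)(C)C(C)(C)C)C1=O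
F4 | step 11 | (1R)-3-[(tert-butyldimethylsilyl)oxy]-4-[(dihydrofuran-2(3H)-ylidene)(methoxy)methyl]-5-(methoxymethylidene)-1-methyl-2,6-dioxocyclohex-3-en-1-yl butanoate | CCCC(=O)O[C@]1(C)C(=O)C(=COC)C(C(OC)=C2CCCO2)=C(O[Si](C)(C)C(C)(C)C)C1=O
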